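Mono adduct stands in these flasks like the level in a stirred tank, fed by lost substrate and drained by its own losses. So work with the fraction of substrate left.

| setting | east | north | flask |
|---|---|---|---|
| substrate | 10 mM | 15 mM | 20 mM |
| gas | 10 mM (held) | 10 mM (held) | 10 mM (held) |
| remark | run made earlier | run made earlier |  |
| time |  |  | 4.0 h |

| run | time / h | mono adduct / % | substrate / % |
|---|---|---|---|
| east | 0.0333 | 10.7 | 84.9 |
| east | 0.133 | 14.4 | 25.8 |
| east | 0.667 | 2.8 | 0.4 |
| east | 3.00 | 0.7 | 0.1 |
| north | 0.0333 | 8.9 | 86.3 |
| north | 0.133 | 13.9 | 34.9 |
| north | 0.667 | 2.6 | 0.2 |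
| north | 3.00 | 1.0 | 0.6 |

(each reading ± 0.3 percentage points)

- when, up to 4.0 h, the flask holds most mono adduct
- the amount of mono adduct, in percent of the substrate charged, at that time
- earliest time at which at least nineteen twentieths of that best amount are there
- latest time at which they still are

How fast does gas-fed substrate loss grow with the charge? Between the first two readings after the start, the east run lost 59.3 mM h⁻¹ and the north run 77.3 mM h⁻¹. That is a factor 1.30, smaller than the factor 1.50 in charge. The same step upward gives the flask 95.4 mM h⁻¹, or 4.77 h⁻¹ of its charge.

How long does mono adduct stay? Take the holding time, the mono adduct level divided by the fraction of the charge lost per hour, read like the lifetime of a pseudo-first-order loss. The readings give 0.0243 h in the east run and 0.0270 h in the north run, so 0.0256 h.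

My own reckoning for the flask's best is therefore 12.2%; it gives no times. The forecast, with “the peak should fall near 45% substrate remaining”, says 15.5% at 0.125 h, within 0.09 h to 0.17 h, which is above mine.

The flask gives 13.0% at 0.107 h, within 0.0729 h to 0.153 h.

    substrate + coupling partner → mono adduct (k = 1.00 L mol⁻¹ s⁻¹)
    coupling partner + mono adduct → bis adduct (k = 0.0290 L mol⁻¹ s⁻¹)
    gas ⇌ coupling partner, rate k3*(csat - [coupling partner]) (kL = 0.00370 s⁻¹)
    mono adduct ⇌ isomer of the product (K = 19.0, k = 0.00940 s⁻¹)
    coupling partner + mono adduct → over-reaction product (k = 0.370 L mol⁻¹ s⁻¹)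

By its best time the flask had lost 46.1% of its substrate, a mean 86.4 mM h⁻¹, and its holding time reads 0.0300 h, longer than 0.0256 h. In the neighbour flask with 80 mM of substrate, the loss is taken as the gas uptake with no coupling partner dissolved, 133 mM h⁻¹; that is 1.67 h⁻¹ of the charge, and 0.0256 h turns it into 4.27%. That neighbour's best stands at 6.69%, above the reckoned level by a factor 1.57.

(All runs come from a simulation on assumed constants; scatter was added.)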